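## Retrosynthetic overview

1. Numbering: tetralone C1 (C=O) to C8a, naphthyl C1'–C8a', with C1' on C4. The plan rests on the C1'–C4' ring. Its four carbons and the C4' oxygen are a 2-substituted furan, and the C4a'–C8a' edge beside C8'–OMe is 3-methoxybenzyne, so the crowded C1'/C8' peri contact is made by cycloaddition.
2. Target 19 ⇐ debenzylation of 18 ⇐ aryne Diels–Alder and acid opening (forms C1'–C8a' and C4'–C4a') of (R)-furyl tetralone 14 with aryne 16 from silyl triflate 15.
3. 14 ⇐ Parham closure of C1–C8a in bromo amide 12 ⇐ stereoretentive boronate-to-furan coupling (C4–furan C2) of 8 ⇐ copper hydride hydroboration of (E)-styryl amide 7, which sets C4.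
4. 7 ⇐ Wittig formation of C3=C4 from aldehyde 3 and the C1–C3 phosphonium salt 4. Aldehyde 3 comes from 2-bromoisovanillin 1.
5. Ring order: the catechol ring and the furan are bought, the tetralone carbocycle closes in step 7, and the naphthol ring closes in step 8, its benzo ring arriving with the aryne.

Key step: step 8

Assumption: the sense of induction in step 5 is taken from simple (E)-β-alkylstyrenes, for which the (S)-ligand is expected to give the (R)-benzylic boronate. A sample of 8 is to be oxidised to the carbinol as a check, and the (R)-ligand is used if the check demands it.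

Remark: C4 keeps one spatial arrangement throughout. It is (R) in 8, 11–14 and 17 and (S) in 18 and 19 only because the CIP ranks of its substituents change.

## Route

Step 1
Reactants: 1 2-bromo-3-hydroxy-4-methoxybenzaldehyde
Product: 2 2-bromo-3,4-dihydroxybenzaldehyde
Conditions: BBr3 (2.5 equiv), CH2Cl2, −78 °C → rt; H2O
Reagents that add atoms: none
Why: Lewis-acid aryl methyl ether cleavage, in which boron binds the C3 phenoxide and the adjacent methoxy oxygen, bromide takes the methyl group in an SN2 step, and the aldehyde and aryl bromide should survive at or below room temperature.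

Step 2
Reactants: 2 2-bromo-3,4-dihydroxybenzaldehyde
Product: 3 3,4-bis(benzyloxy)-2-bromobenzaldehyde
Conditions: BnBr (2.4 equiv), K2CO3, DMF, 60 °C
Reagents that add atoms: benzyl bromide BrCc1ccccc1
Why: Williamson ether synthesis on both phenoxides, with benzyl chosen because it survives organolithiums, copper hydride, fluoride and cold TFA and is removed by hydrogenolysis without touching the C8' methyl ether.

Step 3
Reactants: 3 3,4-bis(benzyloxy)-2-bromobenzaldehyde; 4 (2-carboxyethyl)triphenylphosphonium bromide
Product: 6 (E)-4-[3,4-bis(benzyloxy)-2-bromophenyl]but-3-enoic acid, via ylide carboxylate 5 (not isolated)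
Conditions: 4 (1.3 equiv), NaHMDS (2.6 equiv), THF, −78 → 0 °C; then 3, → rt; 1 M HCl work-up
Reagents that add atoms: (2-carboxyethyl)triphenylphosphonium bromide 4 OC(=O)CC[P+](c1ccccc1)(c1ccccc1)c1ccccc1.[Br-]
Why: Wittig olefination with the carboxylate-bearing ylide 5, which with aromatic aldehydes is known to give (E)-4-arylbut-3-enoic acids, so C3=C4 forms with defined geometry and C1–C3 arrive in one piece.

Step 4
Reactants: 6 (E)-4-[3,4-bis(benzyloxy)-2-bromophenyl]but-3-enoic acid
Product: 7 (E)-4-[3,4-bis(benzyloxy)-2-bromophenyl]-N,N-diethylbut-3-enamide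
Conditions: Et2NH, DCC, HOBt, CH2Cl2, 0 °C → rt
Reagents that add atoms: diethylamine CCNCC
Why: Carbodiimide/HOBt amidation under near-neutral conditions leaves the styrene-conjugated alkene in place, and the diethylamide is inert enough for step 6 yet is a proven internal electrophile for step 7.

Step 5
Reactants: 7 (E)-4-[3,4-bis(benzyloxy)-2-bromophenyl]-N,N-diethylbut-3-enamide
Product: 8 (R)-4-[3,4-bis(benzyloxy)-2-bromophenyl]-N,N-diethyl-4-(4,4,5,5-tetramethyl-1,3,2-dioxaborolan-2-yl)butanamide
Conditions: CuCl (5 mol %), NaOt-Bu (10 mol %), (S)-DTBM-SEGPHOS (5.5 mol %), HBpin (1.5 equiv), toluene, rt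
Reagents that add atoms: pinacolborane B1OC(C)(C)C(C)(C)O1
Why: Copper hydride-catalysed Markovnikov hydroboration of a β-substituted styrene, in which ligand-controlled syn hydrocupration puts copper on benzylic C4 from one alkene face and σ-bond metathesis with HBpin replaces it with retention, setting C4 as (R), while this catalyst tolerates the aryl bromide, benzyl ethers and tertiary amide.

Step 6
Reactants: 8 (R)-4-[3,4-bis(benzyloxy)-2-bromophenyl]-N,N-diethyl-4-(4,4,5,5-tetramethyl-1,3,2-dioxaborolan-2-yl)butanamide; 9 furan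
Product: 12 (R)-4-[3,4-bis(benzyloxy)-2-bromophenyl]-N,N-diethyl-4-(furan-2-yl)butanamide, via 2-lithiofuran 10 (not isolated), via lithium furyl boronate complex 11 (not isolated)
Conditions: furan (1.15 equiv), n-BuLi (1.1 equiv), THF, −78 °C → rt; 8, −78 °C; NBS (1.1 equiv), THF, −78 °C; aq Na2S2O3
Reagents that add atoms: furan 9 c1ccoc1
Why: Enantiospecific sp2–sp3 coupling of a secondary boronic ester with a lithiated furan, in which bromination of furan C5 in boronate 11 triggers a 1,2-metallate shift of C4 from boron to furan C2 with retention and loss of bromide and the boryl group restores the furan, so the configuration of 8 is carried over.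

Step 7
Reactants: 12 (R)-4-[3,4-bis(benzyloxy)-2-bromophenyl]-N,N-diethyl-4-(furan-2-yl)butanamide
Product: 14 (R)-7,8-bis(benzyloxy)-4-(furan-2-yl)-3,4-dihydronaphthalen-1(2H)-one, via aryllithium 13 (not isolated)
Conditions: t-BuLi (2.1 equiv), THF, −78 → −20 °C; sat. aq NH4Cl
Reagents that add atoms: none
Why: Parham cyclisation, in which bromine–lithium exchange outruns deprotonation at −78 °C, aryllithium 13 attacks the amide in a 6-exo mode to close C1–C8a at the position Friedel–Crafts acylation would not choose, and the tetrahedral adduct holds until the quench, so neither over-addition nor base contact with H-4 is expected.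

Step 8
Reactants: 14 (R)-7,8-bis(benzyloxy)-4-(furan-2-yl)-3,4-dihydronaphthalen-1(2H)-one; 15 3-methoxy-2-(trimethylsilyl)phenyl trifluoromethanesulfonate
Product: 18 (S)-7,8-bis(benzyloxy)-4-(4-hydroxy-8-methoxynaphthalen-1-yl)-3,4-dihydronaphthalen-1(2H)-one, via 3-methoxybenzyne 16 (not isolated), via oxa-bridged cycloadduct 17 (not isolated)
Conditions: 15 (1.8 equiv), CsF (4 equiv), MeCN, 0 °C → rt; then, in the same flask, CH2Cl2, excess TFA, 0 °C
Reagents that add atoms: 3-methoxy-2-(trimethylsilyl)phenyl trifluoromethanesulfonate 15 COc1cccc(OS(=O)(=O)C(F)(F)F)c1[Si](C)(C)C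
Why: Fluoride removes the silyl group of 15 and triflate departs, giving 3-methoxybenzyne 16, whose C–O dipole distorts the triple bond so that the carbon meta to OMe is the electrophilic end. The furan of 14 adds in a concerted but asynchronous intermolecular [4+2], the known aryne–furan Diels–Alder shown for 2-sec-alkyl and C-glycosyl furans: free C5, the more nucleophilic α-carbon because the developing charge lands on alkyl-bearing C2, bonds first to that end (C4'–C4a'), and C2 then closes on the carbon beside OMe (C1'–C8a'), so the new six-membered ring is closed by cycloaddition as oxa-bridged 17. The selectivity needed is this head-to-head orientation, which is secured by the aryne polarisation and the C2 alkyl donor and helped by the long, late C1'···C8a' contact in the transition state and by the methoxy methyl turning away from the aryne; the bulk of the tetralone residue works against it, so the 5-methoxy regioisomer must be expected as a by-product to be removed by chromatography. TFA then ionises only the C1'–O bond (tertiary, allylic, benzylic and ortho to C8'–OMe, whereas a C4' cation would be secondary and meta to OMe), and loss of H-4' gives the 4-alkyl-1-naphthol, the known acid isomerisation of 1,4-epoxy-1,4-dihydronaphthalenes. The two bridgehead centres of 17 form without control and are erased on aromatisation, so both diastereomers converge. C4 keeps its configuration provided proton loss from C4' is faster than migration or loss of H-4, which is why a cold, non-nucleophilic acid medium is used.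

Step 9
Reactants: 18 (S)-7,8-bis(benzyloxy)-4-(4-hydroxy-8-methoxynaphthalen-1-yl)-3,4-dihydronaphthalen-1(2H)-one
Product: 19 (S)-7,8-dihydroxy-4-(4-hydroxy-8-methoxynaphthalen-1-yl)-3,4-dihydronaphthalen-1(2H)-one
Conditions: H2 (1 atm), 10 % Pd/C, EtOAc–MeOH, rt; work-up under argon
Reagents that add atoms: none
Why: Catalytic hydrogenolysis of the two aryl benzyl ethers at 1 atm is faster than reduction of the hydrogen-bonded aryl ketone or the naphthalene, the methyl ether and the C4 stereocentre are inert, and air is excluded because catechol and naphthol oxidise easily.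

## Compound list

1 | 2-bromo-3-hydroxy-4-methoxybenzaldehyde | COc1ccc(C=O)c(Br)c1O | starting material
2 | 2-bromo-3,4-dihydroxybenzaldehyde | O=Cc1ccc(O)c(O)c1Br | intermediate
3 | 3,4-bis(benzyloxy)-2-bromobenzaldehyde | O=Cc1ccc(OCc2ccccc2)c(OCc2ccccc2)c1Br | intermediate
4 | (2-carboxyethyl)triphenylphosphonium bromide | OC(=O)CC[P+](c1ccccc1)(c1ccccc1)c1ccccc1.[Br-] | starting material
5 | sodium 3-(triphenylphosphoranylidene)propanoate (ylide carboxylate) | [Na+].[O-]C(=O)C[CH-][P+](c1ccccc1)(c1ccccc1)c1ccccc1 | intermediate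
6 | (E)-4-[3,4-bis(benzyloxy)-2-bromophenyl]but-3-enoic acid | OC(=O)C/C=C/c1ccc(OCc2ccccc2)c(OCc2ccccc2)c1Br | intermediate
7 | (E)-4-[3,4-bis(benzyloxy)-2-bromophenyl]-N,N-diethylbut-3-enamide | CCN(CC)C(=O)C/C=C/c1ccc(OCc2ccccc2)c(OCc2ccccc2)c1Br | intermediate
8 | (R)-4-[3,4-bis(benzyloxy)-2-bromophenyl]-N,N-diethyl-4-(4,4,5,5-tetramethyl-1,3,2-dioxaborolan-2-yl)butanamide | CC1(C)OB(OC1(C)C)[C@@H](c2ccc(OCc3ccccc3)c(OCc3ccccc3)c2Br)CCC(=O)N(CC)CC | intermediate
9 | furan | c1ccoc1 | starting material
10 | 2-lithiofuran | [Li]c1ccco1 | intermediate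
11 | lithium (R)-furan-2-yl boronate complex of 8 | [Li+].CC1(C)O[B-](OC1(C)C)(c1ccco1)[C@@H](c1ccc(OCc2ccccc2)c(OCc2ccccc2)c1Br)CCC(=O)N(CC)CC | intermediate
12 | (R)-4-[3,4-bis(benzyloxy)-2-bromophenyl]-N,N-diethyl-4-(furan-2-yl)butanamide | o1cccc1[C@@H](c2ccc(OCc3ccccc3)c(OCc3ccccc3)c2Br)CCC(=O)N(CC)CC | intermediate
13 | (R)-4-[3,4-bis(benzyloxy)-2-lithiophenyl]-N,N-diethyl-4-(furan-2-yl)butanamide (aryllithium) | o1cccc1[C@@H](c2ccc(OCc3ccccc3)c(OCc3ccccc3)c2[Li])CCC(=O)N(CC)CC | intermediate
14 | (R)-7,8-bis(benzyloxy)-4-(furan-2-yl)-3,4-dihydronaphthalen-1(2H)-one | o1cccc1[C@@H]2CCC(=O)c3c2ccc(OCc4ccccc4)c3OCc4ccccc4 | intermediate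
15 | 3-methoxy-2-(trimethylsilyl)phenyl trifluoromethanesulfonate | COc1cccc(OS(=O)(=O)C(F)(F)F)c1[Si](C)(C)C | starting material
16 | 3-methoxybenzyne (1-methoxy-2,3-didehydrobenzene) | COC1=CC=CC#C1 | intermediate
17 | (4R)-7,8-bis(benzyloxy)-4-(8-methoxy-1,4-epoxy-1,4-dihydronaphthalen-1-yl)-3,4-dihydronaphthalen-1(2H)-one, both bridgehead diastereomers | COc1cccc2C3C=CC(O3)([C@@H]4CCC(=O)c5c4ccc(OCc6ccccc6)c5OCc6ccccc6)c12 | intermediate
18 | (S)-7,8-bis(benzyloxy)-4-(4-hydroxy-8-methoxynaphthalen-1-yl)-3,4-dihydronaphthalen-1(2H)-one | COc1cccc2c(O)ccc([C@@H]3CCC(=O)c4c3ccc(OCc6ccccc6)c4OCc6ccccc6)c12 | intermediate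
19 | (S)-7,8-dihydroxy-4-(4-hydroxy-8-methoxynaphthalen-1-yl)-3,4-dihydronaphthalen-1(2H)-one (CNP0535815.1) | COc1cccc2c(O)ccc([C@@H]3CCC(=O)c4c3ccc(O)c4O)c12 | target

Total step count: 9
Longest linear sequence: 9 steps (1 → 19); compounds 4, 9 and 15 are bought.

## Steps most likely to fail

**Step 8.**
- What may go wrong: the furan may add in the head-to-tail orientation if repulsion between the tetralone residue and the methoxy oxygen outweighs the aryne polarisation. Slow aromatisation may also let H-4 migrate or leave, which would erode the C4 configuration.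
- Fallback (from 8, back at 18): a removable silyl group on furan C5 takes over the regiocontrol. Purchased 2-(trimethylsilyl)furan F1 is lithiated at its free α-position (n-BuLi, THF) and coupled with 8 as in step 6 (NBS, −78 °C) to give the silylfuryl amide F2. Treatment with t-BuLi as in step 7 closes it to the silylfuryl tetralone F3. With 15 and CsF, the silicon-bearing C5 is the more nucleophilic α-carbon (β-silicon stabilisation plus alkyl-stabilised charge at C2) and also the bulkier one. It should therefore go to the open, electrophilic aryne carbon and give the bridgehead silane F4. Cold TFA ionises C1'–O as before, and the silyl group leaves C4' in place of the proton, ahead of any event at H-4, which gives 18.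

**Step 6.**
- What may go wrong: 2-lithiofuran may add to the amide; boronate formation or migration may be sluggish at the hindered ortho-bromobenzylic carbon; the product furan may be brominated; or single-electron oxidation of 11 may cause loss of configuration.
- Fallback (from 3, back at 12): the furan is attached before C4 becomes stereogenic, and C4 is set by hydrogenation. 2-Lithiofuran 10 adds to aldehyde 3 to give the racemic aryl furyl carbinol F5, and MnO2 (CH2Cl2) gives the aryl furyl ketone F6. Ylide 5 (THF, reflux) gives the 4-aryl-4-furylbut-3-enoic acids, from which the (E)-acid F7 is separated; the other isomer can be used with the mirror-image catalyst. Carboxyl-directed hydrogenation with an iridium spiro-phosphine-oxazoline catalyst (H2, Et3N, MeOH) leaves the aryl bromide, benzyl ethers and furan alone and gives the (R)-butanoic acid F8. Amidation as in step 4 gives 12.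

**Step 5.**
- What may go wrong: hydrocupration may be slow or misdirected, with copper at C3 through amide chelation; base may shift the alkene into conjugation with the amide, followed by conjugate reduction; or facial selectivity may be poor next to the ortho bromine.
- Fallback (from 3, back at 12): boron is placed on the benzylic carbon by conjugate borylation and the missing carbon is added afterwards. A Horner–Wadsworth–Emmons reaction of 3 with tert-butyl diethylphosphonoacetate (NaH, THF) gives the tert-butyl cinnamate F9. CuCl, NaOt-Bu and a Josiphos-type ligand with B2pin2 and MeOH give the (R)-β-boryl ester F10. Coupling with 10 and NBS as in step 6 gives the furyl propanoate F11. TMSOTf/2,6-lutidine followed by water frees the propanoic acid F12. i-BuOCOCl/NMM and then TMSCHN2 give the diazoketone F13. Silver benzoate-catalysed Wolff rearrangement in the presence of Et2NH (Arndt–Eistert homologation) gives 12.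

## Further compounds

F1 | step 8 | 2-(trimethylsilyl)furan (purchased) | C[Si](C)(C)c1ccco1
F2 | step 8 | (R)-4-[3,4-bis(benzyloxy)-2-bromophenyl]-N,N-diethyl-4-[5-(trimethylsilyl)furan-2-yl]butanamide | C[Si](C)(C)c1ccc(o1)[C@@H](c2ccc(OCc3ccccc3)c(OCc3ccccc3)c2Br)CCC(=O)N(CC)CC
F3 | step 8 | (R)-7,8-bis(benzyloxy)-4-[5-(trimethylsilyl)furan-2-yl]-3,4-dihydronaphthalen-1(2H)-one | C[Si](C)(C)c1ccc(o1)[C@@H]2CCC(=O)c3c2ccc(OCc4ccccc4)c3OCc4ccccc4
F4 | step 8 | (4R)-7,8-bis(benzyloxy)-4-[8-methoxy-4-(trimethylsilyl)-1,4-epoxy-1,4-dihydronaphthalen-1-yl]-3,4-dihydronaphthalen-1(2H)-one, both bridgehead diastereomers | COc1cccc2C3([Si](C)(C)C)C=CC(O3)([C@@H]4CCC(=O)c5c4ccc(OCc6ccccc6)c5OCc6ccccc6)c12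
F5 | step 6 | [3,4-bis(benzyloxy)-2-bromophenyl](furan-2-yl)methanol, racemic | OC(c1ccco1)c1ccc(OCc2ccccc2)c(OCc2ccccc2)c1Br
F6 | step 6 | [3,4-bis(benzyloxy)-2-bromophenyl](furan-2-yl)methanone | O=C(c1ccco1)c1ccc(OCc2ccccc2)c(OCc2ccccc2)c1Br
F7 | step 6 | (E)-4-[3,4-bis(benzyloxy)-2-bromophenyl]-4-(furan-2-yl)but-3-enoic acid | OC(=O)C/C=C(/c1ccco1)c1ccc(OCc2ccccc2)c(OCc2ccccc2)c1Br
F8 | step 6 | (R)-4-[3,4-bis(benzyloxy)-2-bromophenyl]-4-(furan-2-yl)butanoic acid | o1cccc1[C@@H](c2ccc(OCc3ccccc3)c(OCc3ccccc3)c2Br)CCC(=O)O
F9 | step 5 | tert-butyl (E)-3-[3,4-bis(benzyloxy)-2-bromophenyl]acrylate | CC(C)(C)OC(=O)/C=C/c1ccc(OCc2ccccc2)c(OCc2ccccc2)c1Br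
F10 | step 5 | tert-butyl (R)-3-[3,4-bis(benzyloxy)-2-bromophenyl]-3-(4,4,5,5-tetramethyl-1,3,2-dioxaborolan-2-yl)propanoate | CC1(C)OB(OC1(C)C)[C@@H](c2ccc(OCc3ccccc3)c(OCc3ccccc3)c2Br)CC(=O)OC(C)(C)C
F11 | step 5 | tert-butyl (R)-3-[3,4-bis(benzyloxy)-2-bromophenyl]-3-(furan-2-yl)propanoate | o1cccc1[C@@H](c2ccc(OCc3ccccc3)c(OCc3ccccc3)c2Br)CC(=O)OC(C)(C)C
F12 | step 5 | (R)-3-[3,4-bis(benzyloxy)-2-bromophenyl]-3-(furan-2-yl)propanoic acid | o1cccc1[C@@H](c2ccc(OCc3ccccc3)c(OCc3ccccc3)c2Br)CC(=O)O
F13 | step 5 | (R)-4-[3,4-bis(benzyloxy)-2-bromophenyl]-1-diazo-4-(furan-2-yl)butan-2-one | o1cccc1[C@@H](c2ccc(OCc3ccccc3)c(OCc3ccccc3)c2Br)CC(=O)C=[N+]=[N-]
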